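(The numbers are invented; what happens was integrated by code.)

21 is the number the examiner lays on the table: the balance of dormant form over electrophile in this flask.

    electrophile + nucleophile ⇌ acid set free + target (K1 = 1.3, k1 = 0.56 /M/min)
    nucleophile + acid set free ⇌ protonated nucleophile, settled at all times (K2 = 70000 /M)
    electrophile ⇌ dormant form (K3 = 21, k3 = 0.054 /min)
    2 nucleophile → homo dimer (k4 = 0.90 /M/min)

electrophile 0.050 M (fed, over 12 min); nucleophile 0.0600 M; time 5.0 h; the fed solution adds 0.20 times the starting volume

- a doubled species enters its step squared and goes two at a time
- charges are per starting volume, the dose included; the dosed solution carries all of it
- what has gone from electrophile into another species counts as reacted, even if it can come back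
- run time (flask): 5.0 h

1. part of the electrophile that has reacted at 5.0 h
2. share of the unused nucleophile that is free and not bound as protonated nucleophile, at 5.0 h

"What does that constant do?" At balance, c(dormant form)/c(electrophile) equals it, so of the electrophile that has not become target, the part still free is the free share, one over one plus the constant: 4.55%.

"Does the balance stand at the reading?" Yes. The dormant step is first order both ways, and integrated it closes on balance exponentially, with forward and backward constants added; its relaxation half-life of 0.204 h is short against 5.0 h.

"But coupling drains the pool meanwhile." Its forward half-life, at the charged concentrations and with the way back not counted, is 0.34 h, against 0.204 h for that relaxation, so these two times do not show that the dormant form keeps pace. But c(nucleophile) stands in the coupling rate, and the dimer step gives nucleophile a first half-life of 0.154 h, shorter than 5.0 h. Integrated in closed form, that step by itself leaves the fraction one over one plus time over that half-life, which is 2.99% of the starting nucleophile at the reading. So I expect coupling to have slowed by then, with the dormant form, the resting state of the electrophile, standing at balance.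

"Then c?" If a share y of the charge has left as target, the free electrophile is one minus y, times the free share. Not knowing y, I take it as zero and commit to 95.5%, a floor; any target lifts c inside a band as wide as the free share.

"And fr?" At the start the binding constant times c(nucleophile) is 4200, so acid set free is taken up as it appears. How much free nucleophile the dimer leaves I have not reckoned, so I give no number.

The forecast says 96% (94% to 97%), on the ground of “about 1/22 of the unconverted pool free”, which puts it above my floor. For fr it says 21% (14% to 30%).

The flask gives 96.2% and 16.1%, both inside the forecast's ranges. So "reacted" here mostly means parked: at 5.00 h the dormant form holds 80.4% of the charge and the target 15.8%. Putting that target share through the free share gives 3.83% of the charge as free electrophile, and the flask shows 3.79%.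

A neighbour charged with 0.085 M of electrophile has the same free share, and its target of 13.6% gives 3.93% left free. Computed, it holds 3.90% and c is 96.1%.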